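The dihydrofuran ring is cut at C2 (benzofuran numbering; C1' is the side-chain CH(CH3), C2' its CH2O). O1, C7a, C3a and the benzylic C3 are the four atoms of an ortho-quinone methide. The single sp3 carbon C2 comes from a chiral 2-(silyloxymethyl)allyl sulfonium ylide that already carries C1' and C2'. One base-mediated [4+1] annulation forms C3-C2 and O1-C2, closes the ring and sets C2. Its precursors are 4-bromo-2-(tosylmethyl)phenol and a twofold-symmetric 2,5-dimethylthiolanium triflate. Desilylation, hydroxyl-directed asymmetric hydrogenation (C1'), Mitsunobu esterification and a Heck reaction complete the target.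

Key step: step 7

Assumption 1 (step 7): the usual model for 2,5-dimethylthiolanium ylides (carbon substituent turned away from the ring, attack anti to the neighbouring ring methyl, inversion on closure) predicts (S) at C2 from the (2S,5S) sulfide, so that enantiomer is used; the antipode, made the same way from (2S,5S)-hexane-2,5-diol, would be taken if the sense proved opposite.

Assumption 2 (step 9): by analogy with other 2-substituted allylic alcohols that carry a heteroatom-bearing stereocentre next to the alkene, Ru(OAc)2[(R)-BINAP] is taken to give (1'S).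

Step 1
Reactants: 1 5-bromo-2-hydroxybenzyl alcohol
Product: 2 4-bromo-2-[(4-methylbenzenesulfonyl)methyl]phenol
Conditions: TolSO2Na, HCO2H/H2O, 40 °C
Reagents that add atoms: sodium p-toluenesulfinate, [Na+].[O-]S(=O)c1ccc(C)cc1
Why: Acid-promoted benzylic substitution of the ortho-hydroxybenzyl alcohol by the sulfur-nucleophilic sulfinate is a standard preparation of 2-(sulfonylmethyl)phenols, and the para-bromine blocks self-condensation at that ring position.

Step 2
Reactants: 3 2-methylidenepropane-1,3-diol
Product: 4 2-{[(tert-butyldimethylsilyl)oxy]methyl}prop-2-en-1-ol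
Conditions: NaH (1 equiv), THF, 0 °C to rt; then TBSCl
Reagents that add atoms: tert-butyldimethylsilyl chloride, CC(C)(C)[Si](C)(C)Cl
Why: Monodeprotonation of the symmetric diol gives a sparingly soluble monosodium alkoxide that is silylated once (Williamson-type O-silylation), so the mono-ether should predominate.

Step 3
Reactants: 4 2-{[(tert-butyldimethylsilyl)oxy]methyl}prop-2-en-1-ol
Product: 5 {[2-(bromomethyl)prop-2-en-1-yl]oxy}(tert-butyl)dimethylsilane
Conditions: CBr4, PPh3, CH2Cl2, 0 °C
Reagents that add atoms: tetrabromomethane, BrC(Br)(Br)Br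
Why: Appel bromination converts the primary allylic alcohol into the bromide under neutral conditions that leave the silyl ether intact.

Step 4
Reactants: 6 (2R,5R)-hexane-2,5-diol
Product: 7 (2R,5R)-hexane-2,5-diyl dimethanesulfonate
Conditions: MsCl, Et3N, CH2Cl2, 0 °C
Reagents that add atoms: methanesulfonyl chloride, CS(=O)(=O)Cl
Why: O-Sulfonylation of both secondary alcohols touches only the O-H bonds, so both carbinol centres keep their configuration.

Step 5
Reactants: 7 (2R,5R)-hexane-2,5-diyl dimethanesulfonate
Product: 8 (2S,5S)-2,5-dimethylthiolane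
Conditions: Na2S·9H2O, DMSO, rt
Reagents that add atoms: sodium sulfide (nonahydrate), [Na+].[Na+].[S-2]
Why: Double SN2 thioetherification (intermolecular, then 5-exo-tet) inverts both centres, so the (2R,5R)-dimesylate should give the trans (2S,5S)-thiolane.

Step 6
Reactants: 5 {[2-(bromomethyl)prop-2-en-1-yl]oxy}(tert-butyl)dimethylsilane; 8 (2S,5S)-2,5-dimethylthiolane
Product: 10 (2S,5S)-1-{2-[(tert-butyldimethylsilyloxy)methyl]prop-2-en-1-yl}-2,5-dimethylthiolan-1-ium trifluoromethanesulfonate, via sulfonium bromide 9 (not isolated)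
Conditions: lithium trifluoromethanesulfonate, CH2Cl2/H2O, rt
Reagents that add atoms: lithium trifluoromethanesulfonate, [Li+].[O-]S(=O)(=O)C(F)(F)F
Why: SN2 S-alkylation by the allylic bromide followed by anion metathesis to the non-nucleophilic triflate prevents dealkylation by bromide, and the twofold symmetry of the sulfide makes its two lone pairs equivalent, so a single sulfonium salt should form.

Step 7
Reactants: 2 4-bromo-2-[(4-methylbenzenesulfonyl)methyl]phenol; 10 (2S,5S)-1-{2-[(tert-butyldimethylsilyloxy)methyl]prop-2-en-1-yl}-2,5-dimethylthiolan-1-ium trifluoromethanesulfonate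
Product: 14 tert-butyl({2-[(2S)-5-bromo-2,3-dihydro-1-benzofuran-2-yl]prop-2-en-1-yl}oxy)dimethylsilane, via ortho-quinone methide 11 (not isolated), via allylic sulfonium ylide 12 (not isolated), via phenoxide-sulfonium betaine 13 (not isolated)
Conditions: 10 (1.5 equiv), Cs2CO3 (3 equiv), MeCN, -20 °C to rt, slow addition of 2
Reagents that add atoms: none
Why: Proposed new method: Cs2CO3 turns 2 into its phenoxide, which loses p-toluenesulfinate by 1,4-elimination to give the ortho-quinone methide 11, and deprotonates 10 at the sulfur-bound allylic CH2 to give ylide 12, whose carbanion adds to the exocyclic CH2 of 11 (bond C3-C2) with rearomatisation to betaine 13, in which the phenoxide displaces the neutral thiolane from the same carbon (bond O1-C2). The closest known reaction type is the base-mediated [4+1] annulation of in situ generated ortho-quinone methides with carbonyl-stabilised sulfonium ylides to 2,3-dihydrobenzofurans, combined with the behaviour of chiral allyl sulfonium ylides in Corey-Chaykovsky epoxidation, whereas a non-carbonyl allyl ylide on a chiral sulfide has not been shown in this annulation. The dihydrofuran ring closes by a 5-exo-tet SN2 substitution with inversion at C2. C2 is the only new stereocentre because the methide terminus is a CH2, and it is controlled by the twofold-symmetric (2S,5S)-thiolane, whose ylide should turn its alkenyl group away from the ring and react on the face anti to the adjacent ring methyl, so that inversion in the closure gives (S). The step needs alpha- over gamma-attack of the allyl ylide, ylide formation at the allylic carbon instead of a ring CH, and closure faster than betaine reversal or epimerisation, which should be secured by the higher acidity and charge density at the sulfur-bound allylic carbon, the tertiary and hindered ring alpha-positions, the irreversibility that rearomatisation confers and the fast five-membered closure onto an allylic carbon bearing a neutral leaving group. Slow release of both partners by the heterogeneous base should keep the unsubstituted methide from oligomerising.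

Step 8
Reactants: 14 tert-butyl({2-[(2S)-5-bromo-2,3-dihydro-1-benzofuran-2-yl]prop-2-en-1-yl}oxy)dimethylsilane
Product: 15 2-[(2S)-5-bromo-2,3-dihydro-1-benzofuran-2-yl]prop-2-en-1-ol
Conditions: TBAF, THF, 0 °C
Reagents that add atoms: none
Why: Fluoride-mediated desilylation frees the primary allylic alcohol, and the aryl bromide, the alkene and the C2 ether are inert to fluoride.

Step 9
Reactants: 15 2-[(2S)-5-bromo-2,3-dihydro-1-benzofuran-2-yl]prop-2-en-1-ol
Product: 16 (2S)-2-[(2S)-5-bromo-2,3-dihydro-1-benzofuran-2-yl]propan-1-ol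
Conditions: Ru(OAc)2[(R)-BINAP] (cat.), H2 (50 atm), MeOH, rt
Reagents that add atoms: none
Why: Hydroxyl-directed asymmetric hydrogenation of a 2-substituted allylic alcohol with Ru(OAc)2[(R)-BINAP] is a known reaction class for 1,1-disubstituted allylic alcohols that bear a neighbouring stereocentre, the bound hydroxyl and the ligand select the alkene face that should give (1'S), and the aryl bromide is not reduced by this catalyst.

Step 10
Reactants: 16 (2S)-2-[(2S)-5-bromo-2,3-dihydro-1-benzofuran-2-yl]propan-1-ol; 17 p-coumaric acid, (2E)-3-(4-hydroxyphenyl)prop-2-enoic acid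
Product: 18 (2S)-2-[(2S)-5-bromo-2,3-dihydro-1-benzofuran-2-yl]propyl (2E)-3-(4-hydroxyphenyl)prop-2-enoate
Conditions: PPh3, DIAD, THF, 0 °C to rt
Reagents that add atoms: none
Why: Mitsunobu esterification activates the primary alcohol and takes the carboxylic acid, far more acidic than the phenol, as the pronucleophile, so 17 needs no protection and C1', which is not the reacting carbon, keeps its configuration.

Step 11
Reactants: 18 (2S)-2-[(2S)-5-bromo-2,3-dihydro-1-benzofuran-2-yl]propyl (2E)-3-(4-hydroxyphenyl)prop-2-enoate; 19 acrylic acid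
Product: 20 (2E)-3-[(2S)-2-{(2S)-1-{[(2E)-3-(4-hydroxyphenyl)prop-2-enoyl]oxy}propan-2-yl}-2,3-dihydro-1-benzofuran-5-yl]prop-2-enoic acid
Conditions: Pd(OAc)2, P(o-tol)3, Et3N, DMF, 100 °C; then dilute HCl
Reagents that add atoms: none
Why: The Heck reaction of the aryl bromide with acrylic acid (as its triethylammonium salt) gives the (E)-cinnamic acid directly by syn-insertion and syn-beta-hydride elimination, and the 1,2-disubstituted coumarate alkene should react far more slowly than the monosubstituted acrylate.

Compound list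
1 | 5-bromo-2-hydroxybenzyl alcohol | OCc1cc(Br)ccc1O | starting material
2 | 4-bromo-2-[(4-methylbenzenesulfonyl)methyl]phenol | Cc1ccc(cc1)S(=O)(=O)Cc1cc(Br)ccc1O | intermediate
3 | 2-methylidenepropane-1,3-diol | C=C(CO)CO | starting material
4 | 2-{[(tert-butyldimethylsilyl)oxy]methyl}prop-2-en-1-ol | C=C(CO)CO[Si](C)(C)C(C)(C)C | intermediate
5 | {[2-(bromomethyl)prop-2-en-1-yl]oxy}(tert-butyl)dimethylsilane | C=C(CBr)CO[Si](C)(C)C(C)(C)C | intermediate
6 | (2R,5R)-hexane-2,5-diol | C[C@@H](O)CC[C@@H](C)O | starting material
7 | (2R,5R)-hexane-2,5-diyl dimethanesulfonate | C[C@@H](OS(C)(=O)=O)CC[C@@H](C)OS(C)(=O)=O | intermediate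
8 | (2S,5S)-2,5-dimethylthiolane | C[C@H]1CC[C@H](C)S1 | intermediate
9 | (2S,5S)-1-{2-[(tert-butyldimethylsilyloxy)methyl]prop-2-en-1-yl}-2,5-dimethylthiolan-1-ium bromide | C[C@H]1CC[C@H](C)[S+]1CC(=C)CO[Si](C)(C)C(C)(C)C.[Br-] | intermediate (not isolated)
10 | (2S,5S)-1-{2-[(tert-butyldimethylsilyloxy)methyl]prop-2-en-1-yl}-2,5-dimethylthiolan-1-ium trifluoromethanesulfonate | C[C@H]1CC[C@H](C)[S+]1CC(=C)CO[Si](C)(C)C(C)(C)C.[O-]S(=O)(=O)C(F)(F)F | intermediate
11 | 4-bromo-6-methylidenecyclohexa-2,4-dien-1-one | C=C1C=C(Br)C=CC1=O | intermediate (not isolated)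
12 | (2S,5S)-1-{2-[(tert-butyldimethylsilyloxy)methyl]prop-2-en-1-id-1-yl}-2,5-dimethylthiolan-1-ium (ylide) | C[C@H]1CC[C@H](C)[S+]1[CH-]C(=C)CO[Si](C)(C)C(C)(C)C | intermediate (not isolated)
13 | 4-bromo-2-{(2R)-3-[(tert-butyldimethylsilyloxy)methyl]-2-[(2S,5S)-2,5-dimethylthiolan-1-ium-1-yl]but-3-en-1-yl}phenolate | [O-]c1ccc(Br)cc1C[C@H](C(=C)CO[Si](C)(C)C(C)(C)C)[S+]1[C@@H](C)CC[C@@H]1C | intermediate (not isolated)
14 | tert-butyl({2-[(2S)-5-bromo-2,3-dihydro-1-benzofuran-2-yl]prop-2-en-1-yl}oxy)dimethylsilane | C=C(CO[Si](C)(C)C(C)(C)C)[C@@H]1Cc2cc(Br)ccc2O1 | intermediate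
15 | 2-[(2S)-5-bromo-2,3-dihydro-1-benzofuran-2-yl]prop-2-en-1-ol | C=C(CO)[C@@H]1Cc2cc(Br)ccc2O1 | intermediate
16 | (2S)-2-[(2S)-5-bromo-2,3-dihydro-1-benzofuran-2-yl]propan-1-ol | C[C@@H](CO)[C@@H]1Cc2cc(Br)ccc2O1 | intermediate
17 | p-coumaric acid | OC(=O)/C=C/c1ccc(O)cc1 | starting material
18 | (2S)-2-[(2S)-5-bromo-2,3-dihydro-1-benzofuran-2-yl]propyl (2E)-3-(4-hydroxyphenyl)prop-2-enoate | C[C@@H](COC(=O)/C=C/c1ccc(O)cc1)[C@@H]1Cc2cc(Br)ccc2O1 | intermediate
19 | acrylic acid | C=CC(=O)O | starting material
20 | (2E)-3-[(2S)-2-{(2S)-1-{[(2E)-3-(4-hydroxyphenyl)prop-2-enoyl]oxy}propan-2-yl}-2,3-dihydro-1-benzofuran-5-yl]prop-2-enoic acid | C[C@@H](COC(=O)/C=C/c1ccc(O)cc1)[C@@H]1Cc2cc(/C=C/C(=O)O)ccc2O1 | target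

Total step count: 11 steps.
Longest linear sequence: 8 steps (3 → 4 → 5 → 10 → 14 → 15 → 16 → 18 → 20, steps 2, 3, 6, 7, 8, 9, 10 and 11; the branch from 6 is equally long).

Steps most likely to fail

Step 7. The allyl ylide may add through its gamma-carbon, the unsubstituted quinone methide may oligomerise before it is trapped, the sulfonium salt may transfer its allyl group to sulfinate or phenoxide, and the facial bias at the ylide carbon may be too small. The fallback uses known chemistry and builds the ring with Pd instead of a ylide. Setting out from 4, oxidation with MnO2 (CH2Cl2, rt) would give 2-{[(tert-butyldimethylsilyl)oxy]methyl}prop-2-enal F1. Wittig methylenation (Ph3PCH3Br, KOtBu, THF, 0 °C) would then give the diene tert-butyl(dimethyl)[(2-methylidenebut-3-en-1-yl)oxy]silane F2. Heck/Tsuji-Trost heteroannulation of F2 with commercial 4-bromo-2-iodophenol (Oc1ccc(Br)cc1I; Pd2(dba)3, a chiral phosphine ligand, K2CO3, toluene, 60 °C) should proceed by oxidative addition at the C-I bond only, arylation of the unsubstituted vinyl terminus and enantioselective attack of the phenoxide on the π-allyl palladium intermediate at the carbon next to the benzylic CH2. This returns to the route at 14.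

Step 9. The catalyst and the C2 centre may be mismatched, which would give poor facial selectivity at the 1,1-disubstituted alkene; the allylic alcohol may isomerise to the aldehyde; or a ruthenium alkyl may open the ring by beta-aryloxide elimination. The fallback changes the directing group and oxidation level, so that a bound carboxylate and not a hydroxyl controls the face. From 15, MnO2 (CH2Cl2) would give 2-[(2S)-5-bromo-2,3-dihydro-1-benzofuran-2-yl]prop-2-enal F3, and Pinnick oxidation (NaClO2, NaH2PO4, 2-methylbut-2-ene, tBuOH/H2O) the acrylic acid 2-[(2S)-5-bromo-2,3-dihydro-1-benzofuran-2-yl]prop-2-enoic acid F4. Hydrogenation of this alpha-substituted acrylic acid with Ru(OAc)2(BINAP), with the ligand enantiomer chosen for the matched case, should give (2R)-2-[(2S)-5-bromo-2,3-dihydro-1-benzofuran-2-yl]propanoic acid F5. Reduction of the acid with BH3·THF, which leaves the aryl bromide alone, returns to the route at 16.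

Step 11. Oxidative addition to the electron-rich aryl bromide may be slow at temperatures where acrylic acid polymerises, the coumarate alkene may be arylated in competition, and the phenolic ester may suffer under hot amine base. The fallback makes the aryl-alkene bond before the coumarate is attached and keeps the acid masked. From 16, a Heck reaction with tert-butyl acrylate (Pd(OAc)2, P(o-tol)3, Et3N, DMF, 100 °C) would give tert-butyl (2E)-3-{(2S)-2-[(2S)-1-hydroxypropan-2-yl]-2,3-dihydro-1-benzofuran-5-yl}prop-2-enoate F6. Mitsunobu esterification with 17 (PPh3, DIAD, THF) would then give (2S)-2-{(2S)-5-[(1E)-3-tert-butoxy-3-oxoprop-1-en-1-yl]-2,3-dihydro-1-benzofuran-2-yl}propyl (2E)-3-(4-hydroxyphenyl)prop-2-enoate F7. Cleavage of the tert-butyl ester with CF3CO2H in CH2Cl2 (anisole as cation scavenger) returns to the route at the target 20.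

Further compounds
F1 | step 7 | 2-{[(tert-butyldimethylsilyl)oxy]methyl}prop-2-enal | C=C(C=O)CO[Si](C)(C)C(C)(C)C
F2 | step 7 | tert-butyl(dimethyl)[(2-methylidenebut-3-en-1-yl)oxy]silane | C=CC(=C)CO[Si](C)(C)C(C)(C)C
F3 | step 9 | 2-[(2S)-5-bromo-2,3-dihydro-1-benzofuran-2-yl]prop-2-enal | C=C(C=O)[C@@H]1Cc2cc(Br)ccc2O1
F4 | step 9 | 2-[(2S)-5-bromo-2,3-dihydro-1-benzofuran-2-yl]prop-2-enoic acid | C=C(C(=O)O)[C@@H]1Cc2cc(Br)ccc2O1
F5 | step 9 | (2R)-2-[(2S)-5-bromo-2,3-dihydro-1-benzofuran-2-yl]propanoic acid | C[C@@H](C(=O)O)[C@@H]1Cc2cc(Br)ccc2O1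
F6 | step 11 | tert-butyl (2E)-3-{(2S)-2-[(2S)-1-hydroxypropan-2-yl]-2,3-dihydro-1-benzofuran-5-yl}prop-2-enoate | C[C@@H](CO)[C@@H]1Cc2cc(/C=C/C(=O)OC(C)(C)C)ccc2O1
F7 | step 11 | (2S)-2-{(2S)-5-[(1E)-3-tert-butoxy-3-oxoprop-1-en-1-yl]-2,3-dihydro-1-benzofuran-2-yl}propyl (2E)-3-(4-hydroxyphenyl)prop-2-enoate | C[C@@H](COC(=O)/C=C/c1ccc(O)cc1)[C@@H]1Cc2cc(/C=C/C(=O)OC(C)(C)C)ccc2O1
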